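**Retrosynthetic overview**
1. Feature: in the naphthalene ring C1'–C2'–C3'–C4'–C4a'–C8a', every carbon except C3' carries a substituent (C1' isoquinolin-7-yl, C2' CH3, C4' OCH3). Removing this single CH contracts the ring to the five-membered ring of an indene. In that indene C4' is an enol ether (former indanone carbonyl) carbon, C2' is its methylated α-carbon, and C1' is an sp3 β-carbon.
2. Key disconnection: C3'–C4' and C2'–C3'. C3' returns as CBr2, which adds to C4'=C2' and enters the ring when the cyclopropane opens. This builds the aromatic ring, keeps the enol oxygen as 4'-OMe, and creates the C7–C1' axis only at that point.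
3. C7–C1' is cut as a rhodium-catalysed 1,4-addition of an isoquinolin-7-ylboronate to 7-(benzyloxy)-2-methylindenone, which comes from 7-hydroxy-1-indanone.
4. The pyridine ring of the isoquinoline is cut at N–C1 and N–C3, giving ammonia and an o-(prop-1-ynyl)acetophenone made from 2'-hydroxy-6'-methoxyacetophenone. C7 is then functionalised by ortho-bromination of the 8-ol.
5. Order of ring formation: pyridine ring, cyclopropane, then the six-membered C1'–C4' ring. One hydrogenolysis removes Br and both benzyl groups, and the atropisomers are separated last.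

Key step: step 14

Assumption: the SMILES holds no descriptor for the C7–C1' axis. The constitution is therefore built as the racemic biaryl, and the ent-atropisomer is taken from it on a chiral phase (step 16). It is recognised by a CD curve that mirrors that of dioncophylleine A.

**Fragment A: indenone**

Step 1
Reactants: 1 7-hydroxy-2,3-dihydro-1H-inden-1-one
Product: 2 7-(benzyloxy)-2,3-dihydro-1H-inden-1-one
Conditions: BnBr, K2CO3, DMF, 60 °C
Reagents that add atoms: benzyl bromide, BrCc1ccccc1
Why: Williamson ether synthesis, in which carbonate deprotonates the chelated phenol and the phenoxide displaces bromide; benzyl is chosen because it is removed in the final hydrogenolysis.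

Step 2
Reactants: 2 7-(benzyloxy)-2,3-dihydro-1H-inden-1-one
Product: 4 7-(benzyloxy)-2-methyl-2,3-dihydro-1H-inden-1-one (racemic), via lithium enolate 3 (not isolated)
Conditions: LiHMDS (1.05 equiv), THF, −78 °C; then MeI, −78 → 0 °C
Reagents that add atoms: iodomethane, CI
Why: Enolate alkylation at C2, the only enolisable position, with one equivalent of hindered amide base at low temperature to limit double methylation; the new C2 centre forms racemic and is planarised again in step 3.

Step 3
Reactants: 4 7-(benzyloxy)-2-methyl-2,3-dihydro-1H-inden-1-one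
Product: 5 4-(benzyloxy)-2-methyl-3-(trimethylsilyloxy)-1H-indene
Conditions: TMSOTf, Et3N, CH2Cl2, 0 °C
Reagents that add atoms: trimethylsilyl trifluoromethanesulfonate, C[Si](C)(C)OS(=O)(=O)C(F)(F)F
Why: Soft enolisation with O-silylation (silyl enol ether formation), which can give only one enol ether because C2–H is the sole α-hydrogen.

Step 4
Reactants: 5 4-(benzyloxy)-2-methyl-3-(trimethylsilyloxy)-1H-indene
Product: 6 7-(benzyloxy)-2-methyl-1H-inden-1-one
Conditions: Pd(OAc)2 (10 mol %), O2 (1 atm), dry DMSO, rt → 45 °C; product kept cold and used promptly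
Reagents that add atoms: none
Why: Saegusa–Ito oxidation in its aerobic catalytic form, in which the enol silane passes its enolate to divalent palladium, syn β-hydride elimination takes the benzylic ring hydrogen at C3, and oxygen returns zerovalent palladium to the divalent state; the benzyl ether and the activated arene, which bromination routes to indenones would attack, are left untouched.

**Fragment B: isoquinolinylboronate**

Step 5
Reactants: 7 2'-hydroxy-6'-methoxyacetophenone
Product: 8 2-acetyl-3-methoxyphenyl trifluoromethanesulfonate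
Conditions: Tf2O, pyridine, CH2Cl2, 0 °C
Reagents that add atoms: trifluoromethanesulfonic anhydride, O=S(=O)(OS(=O)(=O)C(F)(F)F)C(F)(F)F
Why: O-sulfonylation of the phenol, which turns this oxygen into a cross-coupling leaving group that the ortho acetyl group activates towards oxidative addition.

Step 6
Reactants: 8 2-acetyl-3-methoxyphenyl trifluoromethanesulfonate; 9 propyne
Product: 10 1-[2-methoxy-6-(prop-1-yn-1-yl)phenyl]ethan-1-one
Conditions: propyne (3 equiv), PdCl2(PPh3)2 (5 mol %), CuI (10 mol %), Et3N, DMF, 60 °C, sealed vessel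
Reagents that add atoms: propyne (9), CC#C
Why: Sonogashira coupling of an electron-poor aryl triflate with a terminal alkyne, which installs the three carbons that become C4, C3 and 3-CH3.

Step 7
Reactants: 10 1-[2-methoxy-6-(prop-1-yn-1-yl)phenyl]ethan-1-one
Product: 12 8-methoxy-1,3-dimethylisoquinoline, via ketimine 11 (not isolated)
Conditions: NH3 (7 M in MeOH), sealed tube, 120 °C
Reagents that add atoms: ammonia, N
Why: Condensation to the N–H ketimine followed by 6-endo-dig addition of nitrogen to the alkyne (isoquinoline synthesis from o-alkynylaryl ketones and ammonia); aromatisation makes the six-membered closure the thermodynamic sink and puts the alkyne methyl at C3.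

Step 8
Reactants: 12 8-methoxy-1,3-dimethylisoquinoline
Product: 13 1,3-dimethylisoquinolin-8-ol
Conditions: 48% aq HBr, AcOH, reflux; then aq NH3 to pH 8
Reagents that add atoms: none
Why: Acidic aryl methyl ether cleavage (bromide attacks the methyl group of the protonated ether) on a fully aromatic heterocycle that has no other group sensitive to hot HBr.

Step 9
Reactants: 13 1,3-dimethylisoquinolin-8-ol
Product: 14 7-bromo-1,3-dimethylisoquinolin-8-ol
Conditions: NBS (1.0 equiv, slow addition), iPr2NH (20 mol %), CH2Cl2, 0 °C
Reagents that add atoms: N-bromosuccinimide, O=C1CCC(=O)N1Br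
Why: Amine-mediated ortho-selective phenol bromination, in which the bromine carrier is hydrogen-bonded to the 8-OH and delivers bromine to C7, the only free ortho position, rather than to the para position C5, just as 1-naphthol is converted to its 2-bromide.

Step 10
Reactants: 14 7-bromo-1,3-dimethylisoquinolin-8-ol
Product: 15 8-(benzyloxy)-7-bromo-1,3-dimethylisoquinoline
Conditions: BnBr (1.05 equiv), K2CO3, DMF, rt
Reagents that add atoms: benzyl bromide, BrCc1ccccc1
Why: Williamson ether synthesis, in which the phenoxide reacts much faster than the ring nitrogen because the two flanking methyl groups shield nitrogen from quaternisation.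

Step 11
Reactants: 15 8-(benzyloxy)-7-bromo-1,3-dimethylisoquinoline
Product: 16 8-(benzyloxy)-1,3-dimethyl-7-(4,4,5,5-tetramethyl-1,3,2-dioxaborolan-2-yl)isoquinoline
Conditions: B2pin2, PdCl2(dppf) (5 mol %), KOAc, 1,4-dioxane, 90 °C
Reagents that add atoms: bis(pinacolato)diboron, CC1(C)OB(OC1(C)C)B1OC(C)(C)C(C)(C)O1
Why: Miyaura borylation, which places boron at C7 under weakly basic conditions and so avoids organolithium reagents that would deprotonate the acidic 1-methyl group.

**Union and end game**

Step 12
Reactants: 6 7-(benzyloxy)-2-methyl-1H-inden-1-one; 16 8-(benzyloxy)-1,3-dimethyl-7-(4,4,5,5-tetramethyl-1,3,2-dioxaborolan-2-yl)isoquinoline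
Product: 17 7-(benzyloxy)-3-[8-(benzyloxy)-1,3-dimethylisoquinolin-7-yl]-2-methyl-2,3-dihydro-1H-inden-1-one (racemic, both C2 epimers, trans expected to dominate)
Conditions: [Rh(cod)OH]2 (3 mol %), KOH (20 mol %), 1,4-dioxane/H2O 10:1, 40 °C; 6 (1.5 equiv) added over 1 h
Reagents that add atoms: none
Why: Hayashi–Miyaura 1,4-addition, in which the aryl group passes from boron to rhodium, the strained and strongly electrophilic indenone double bond inserts with the aryl at the β-carbon C3, and water releases the ketone; C3 forms racemic under the achiral cod ligand, and the epimerisable C2 centre is irrelevant because step 13 planarises it.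

Step 13
Reactants: 17 7-(benzyloxy)-3-[8-(benzyloxy)-1,3-dimethylisoquinolin-7-yl]-2-methyl-2,3-dihydro-1H-inden-1-one
Product: 19 4-(benzyloxy)-1-[8-(benzyloxy)-1,3-dimethylisoquinolin-7-yl]-3-methoxy-2-methyl-1H-indene (racemic at C1), via dimethyl ketal 18 (not isolated)
Conditions: HC(OMe)3 (10 equiv), TsOH·H2O (1.1 equiv), toluene, 60 °C, then 105 °C with slow distillation of volatiles; cold aq NaHCO3; short plug of basic alumina, used at once
Reagents that add atoms: trimethyl orthoformate, COC(OC)OC
Why: Orthoformate ketalisation followed by acid-catalysed loss of methanol, where only C2 carries an α-hydrogen so only one enol ether can form, acid cannot move the double bond towards C1, and the nitrogen is masked as its tosylate salt (a mild acid catalyst of pyridinium tosylate strength), which avoids the N-methylation that enolate O-alkylation would risk.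

Step 14
Reactants: 19 4-(benzyloxy)-1-[8-(benzyloxy)-1,3-dimethylisoquinolin-7-yl]-3-methoxy-2-methyl-1H-indene; 20 bromoform
Product: 23 8-(benzyloxy)-7-[5-(benzyloxy)-3-bromo-4-methoxy-2-methylnaphthalen-1-yl]-1,3-dimethylisoquinoline (racemic axis), via dibromocyclopropane adduct 21 (not isolated), via methoxy-stabilised bromoallyl cation 22 (not isolated)
Conditions: CHBr3 (6 equiv), KOtBu (5 equiv, solid, in portions over 2 h), toluene, −30 °C → rt
Reagents that add atoms: bromoform (20), BrC(Br)Br
Why: tert-Butoxide takes the proton of bromoform and CBr3− loses bromide; the singlet, electrophilic carbene adds in one concerted [2+1] step to the C4'=C2' bond (indene C3=C2) of 19, on the face away from the C1' isoquinolinyl group, and closes the cyclopropane of 21. In 21 the endo C–Br bond ionises while the shared C4'–C2' bond opens by a disrotatory two-electron electrocyclic process, so the three- and five-membered rings merge into the six-membered ring of 22, a 2-bromoallyl cation that the methoxy oxygen carries as an oxocarbenium ion; base then removes the doubly benzylic C1'–H next to the cationic terminus C2', and the ring becomes aromatic with C3'–C4' and C2'–C3' as the two new bonds. The closest known reaction type is the dihalocarbene ring enlargement of indenes to 2-halonaphthalenes and of cyclic enol ethers to α-halo enones. No stereocentre is left: the three centres of 21 are erased, and the C7–C1' axis, which exists only after aromatisation, forms racemic. The step needs site selectivity for the enol ether over the isoquinoline nitrogen, the arenes and the benzylic C–H bonds, which its nucleophilicity as a tetrasubstituted donor alkene and the two methyl groups around nitrogen should secure, and it needs proton loss from C1' rather than from the 2'-methyl group, which the gain in aromaticity secures. It also needs carbene capture to outrun a base-induced 1,3-proton shift of the 1H-indene, which would place the new carbon between C1' and C2'; the base is therefore fed slowly into an excess of the unhindered and kinetically more acidic bromoform, so that free alkoxide never accumulates next to the shielded C1'–H.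

Step 15
Reactants: 23 8-(benzyloxy)-7-[5-(benzyloxy)-3-bromo-4-methoxy-2-methylnaphthalen-1-yl]-1,3-dimethylisoquinoline
Product: 24 7-(5-hydroxy-4-methoxy-2-methylnaphthalen-1-yl)-1,3-dimethylisoquinolin-8-ol (racemic dioncophylleine A)
Conditions: H2 (1 atm), 10% Pd/C, NaOAc (3 equiv), MeOH/EtOAc 1:1, rt
Reagents that add atoms: none
Why: Catalytic hydrogenolysis that cleaves the aryl C–Br bond and both benzylic C–O bonds in one operation; acetate takes up HBr so the isoquinoline stays unprotonated and is not ring-hydrogenated, and an inorganic base is used because amine bases slow O-debenzylation on Pd/C.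

Step 16
Reactants: 24 racemic dioncophylleine A
Product: 25 ent-dioncophylleine A (single atropisomer at the C7–C1' axis, mirror image of dioncophylleine A)
Conditions: preparative HPLC, cellulose tris(3,5-dimethylphenylcarbamate) phase, n-hexane/iPrOH/Et2NH, rt
Reagents that add atoms: none
Why: Enantiomer separation on a chiral stationary phase, feasible because the axis is flanked by 8-OH, 2'-CH3 and the peri-fused ring (C8a'/C8'–H), so rotation should be slow at room temperature; the ent-series is assigned by comparing its CD curve with a calculated one.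

**Compound list**
1 | 7-hydroxy-2,3-dihydro-1H-inden-1-one | O=C1CCc2cccc(O)c12 | starting material
2 | 7-(benzyloxy)-2,3-dihydro-1H-inden-1-one | O=C1CCc2cccc(OCc3ccccc3)c12 | intermediate
3 | lithium enolate of 2 (not isolated) | [Li]OC1=CCc2cccc(OCc3ccccc3)c12 | intermediate
4 | 7-(benzyloxy)-2-methyl-2,3-dihydro-1H-inden-1-one (racemic) | CC1Cc2cccc(OCc3ccccc3)c2C1=O | intermediate
5 | 4-(benzyloxy)-2-methyl-3-(trimethylsilyloxy)-1H-indene | CC1=C(O[Si](C)(C)C)c2c(OCc3ccccc3)cccc2C1 | intermediate
6 | 7-(benzyloxy)-2-methyl-1H-inden-1-one | CC1=Cc2cccc(OCc3ccccc3)c2C1=O | intermediate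
7 | 2'-hydroxy-6'-methoxyacetophenone | CC(=O)c1c(O)cccc1OC | starting material
8 | 2-acetyl-3-methoxyphenyl trifluoromethanesulfonate | CC(=O)c1c(OS(=O)(=O)C(F)(F)F)cccc1OC | intermediate
9 | propyne | CC#C | starting material
10 | 1-[2-methoxy-6-(prop-1-yn-1-yl)phenyl]ethan-1-one | CC#Cc1cccc(OC)c1C(C)=O | intermediate
11 | 1-[2-methoxy-6-(prop-1-yn-1-yl)phenyl]ethan-1-imine (not isolated) | CC#Cc1cccc(OC)c1C(C)=N | intermediate
12 | 8-methoxy-1,3-dimethylisoquinoline | COc1cccc2cc(C)nc(C)c12 | intermediate
13 | 1,3-dimethylisoquinolin-8-ol | Cc1cc2cccc(O)c2c(C)n1 | intermediate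
14 | 7-bromo-1,3-dimethylisoquinolin-8-ol | Cc1cc2ccc(Br)c(O)c2c(C)n1 | intermediate
15 | 8-(benzyloxy)-7-bromo-1,3-dimethylisoquinoline | Cc1cc2ccc(Br)c(OCc3ccccc3)c2c(C)n1 | intermediate
16 | 8-(benzyloxy)-1,3-dimethyl-7-(4,4,5,5-tetramethyl-1,3,2-dioxaborolan-2-yl)isoquinoline | Cc1cc2ccc(B3OC(C)(C)C(C)(C)O3)c(OCc3ccccc3)c2c(C)n1 | intermediate
17 | 7-(benzyloxy)-3-[8-(benzyloxy)-1,3-dimethylisoquinolin-7-yl]-2-methyl-2,3-dihydro-1H-inden-1-one (racemic, C2 epimers) | O=C1C(C)C(c2ccc3cc(C)nc(C)c3c2OCc2ccccc2)c2cccc(OCc3ccccc3)c12 | intermediate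
18 | 8-(benzyloxy)-7-[4-(benzyloxy)-3,3-dimethoxy-2-methyl-2,3-dihydro-1H-inden-1-yl]-1,3-dimethylisoquinoline (not isolated) | COC1(OC)C(C)C(c2ccc3cc(C)nc(C)c3c2OCc2ccccc2)c2cccc(OCc3ccccc3)c12 | intermediate
19 | 4-(benzyloxy)-1-[8-(benzyloxy)-1,3-dimethylisoquinolin-7-yl]-3-methoxy-2-methyl-1H-indene (racemic) | COC1=C(C)C(c2ccc3cc(C)nc(C)c3c2OCc2ccccc2)c2cccc(OCc3ccccc3)c12 | intermediate
20 | bromoform | BrC(Br)Br | starting material
21 | 2-(benzyloxy)-6-[8-(benzyloxy)-1,3-dimethylisoquinolin-7-yl]-1,1-dibromo-1a-methoxy-6a-methyl-1,1a,6,6a-tetrahydrocyclopropa[a]indene (racemic, CBr2 expected anti to the isoquinolinyl group, not isolated) | COC12c3c(OCc4ccccc4)cccc3C(c3ccc4cc(C)nc(C)c4c3OCc3ccccc3)C1(C)C2(Br)Br | intermediate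
22 | ring-enlarged 2-bromoallyl cation in its oxocarbenium form, bromide as counter-ion (not isolated) | C[O+]=C1C(Br)=C(C)C(c2ccc3cc(C)nc(C)c3c2OCc2ccccc2)c2cccc(OCc3ccccc3)c12.[Br-] | intermediate
23 | 8-(benzyloxy)-7-[5-(benzyloxy)-3-bromo-4-methoxy-2-methylnaphthalen-1-yl]-1,3-dimethylisoquinoline (racemic axis) | COc1c(Br)c(C)c(-c2ccc3cc(C)nc(C)c3c2OCc2ccccc2)c2cccc(OCc3ccccc3)c12 | intermediate
24 | racemic dioncophylleine A | COc1cc(C)c(-c2ccc3cc(C)nc(C)c3c2O)c2cccc(O)c12 | intermediate
25 | ent-dioncophylleine A (single atropisomer; SMILES cannot encode the axis) | COc1cc(C)c(-c2ccc3cc(C)nc(C)c3c2O)c2cccc(O)c12 | target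

**Step count**
- Total steps: 16.
- Longest linear sequence: 12 (steps 5–16, from 7).

**Steps most likely to fail**

1. **Step 14.**
   - What may go wrong: a base-induced 1,3-proton shift of the indene before carbene capture; loss of carbene to ylide formation at nitrogen or to insertion into benzylic C–H bonds; dealkylation of the oxocarbenium ion by bromide.
   - Fallback: base-free methylene transfer followed by oxidative opening, setting out from 17 and returning at 24.
   - Ketone 17 is treated with TMSOTf/Et3N to give the trimethylsilyl enol ether F1.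
   - Simmons–Smith cyclopropanation in the Et2Zn/CH2I2 form (CH2Cl2, excess reagent because of the basic nitrogen) gives the siloxycyclopropane F2.
   - FeCl3 in DMF cleaves the shared bond by one-electron oxidation, as in the Saegusa ring enlargement of siloxycyclopropanes, to give the ring-enlarged β-chloro ketone F3.
   - NaOAc in MeOH removes HCl with aromatisation to the naphthol F4.
   - MeI/K2CO3 in acetone gives the methyl ether F5, which differs from 23 only in lacking bromine. Under the conditions of step 15 it gives 24.

2. **Step 12.**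
   - What may go wrong: protodeboronation of the electron-rich ortho-alkoxy boronate and base-induced oligomerisation of the indenone, both outrunning a slow insertion into the α-methylated double bond.
   - Fallback: organomagnesium/copper conjugate addition, setting out from bromide 15 (the borylation is skipped) and indenone 6, and returning at 17.
   - Bromine–magnesium exchange with iPrMgCl·LiCl in THF (0 °C → rt), assisted by the ortho benzyloxy group, gives [8-(benzyloxy)-1,3-dimethylisoquinolin-7-yl]magnesium chloride F6.
   - F6 adds 1,4 to 6 under CuBr·SMe2 catalysis (10 mol %) at −78 °C. Aqueous NH4Cl work-up gives 17.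

3. **Step 13.**
   - What may go wrong: incomplete ketalisation of a hindered carbonyl group that the ortho-alkoxy arene deactivates, and hydrolysis of the enol ether during isolation.
   - Fallback: a silyl enol ether carries the ring enlargement and the methyl group is added afterwards, setting out from 17 and returning at 23.
   - TBSOTf/Et3N in CH2Cl2 gives the tert-butyldimethylsilyl enol ether F7.
   - CHBr3/KOtBu as in step 14 gives the dibromocyclopropane F8, which opens and loses HBr to the silyl naphthyl ether F9.
   - TBAF in THF frees the bromonaphthol F10.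
   - MeI/K2CO3 in acetone gives 23.

**Further compounds**
F1 | step 14 | 4-(benzyloxy)-1-[8-(benzyloxy)-1,3-dimethylisoquinolin-7-yl]-2-methyl-3-(trimethylsilyloxy)-1H-indene | C[Si](C)(C)OC1=C(C)C(c2ccc3cc(C)nc(C)c3c2OCc2ccccc2)c2cccc(OCc3ccccc3)c12
F2 | step 14 | 2-(benzyloxy)-6-[8-(benzyloxy)-1,3-dimethylisoquinolin-7-yl]-6a-methyl-1a-(trimethylsilyloxy)-1,1a,6,6a-tetrahydrocyclopropa[a]indene | C[Si](C)(C)OC12c3c(OCc4ccccc4)cccc3C(c3ccc4cc(C)nc(C)c4c3OCc3ccccc3)C1(C)C2
F3 | step 14 | 8-(benzyloxy)-4-[8-(benzyloxy)-1,3-dimethylisoquinolin-7-yl]-3-chloro-3-methyl-3,4-dihydronaphthalen-1(2H)-one | O=C1CC(C)(Cl)C(c2ccc3cc(C)nc(C)c3c2OCc2ccccc2)c2cccc(OCc3ccccc3)c12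
F4 | step 14 | 8-(benzyloxy)-4-[8-(benzyloxy)-1,3-dimethylisoquinolin-7-yl]-3-methylnaphthalen-1-ol | Oc1cc(C)c(-c2ccc3cc(C)nc(C)c3c2OCc2ccccc2)c2cccc(OCc3ccccc3)c12
F5 | step 14 | 8-(benzyloxy)-7-[5-(benzyloxy)-4-methoxy-2-methylnaphthalen-1-yl]-1,3-dimethylisoquinoline | COc1cc(C)c(-c2ccc3cc(C)nc(C)c3c2OCc2ccccc2)c2cccc(OCc3ccccc3)c12
F6 | step 12 | [8-(benzyloxy)-1,3-dimethylisoquinolin-7-yl]magnesium chloride | Cc1cc2ccc([Mg]Cl)c(OCc3ccccc3)c2c(C)n1
F7 | step 13 | 4-(benzyloxy)-1-[8-(benzyloxy)-1,3-dimethylisoquinolin-7-yl]-3-(tert-butyldimethylsilyloxy)-2-methyl-1H-indene | CC(C)(C)[Si](C)(C)OC1=C(C)C(c2ccc3cc(C)nc(C)c3c2OCc2ccccc2)c2cccc(OCc3ccccc3)c12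
F8 | step 13 | 2-(benzyloxy)-6-[8-(benzyloxy)-1,3-dimethylisoquinolin-7-yl]-1,1-dibromo-1a-(tert-butyldimethylsilyloxy)-6a-methyl-1,1a,6,6a-tetrahydrocyclopropa[a]indene | CC(C)(C)[Si](C)(C)OC12c3c(OCc4ccccc4)cccc3C(c3ccc4cc(C)nc(C)c4c3OCc3ccccc3)C1(C)C2(Br)Br
F9 | step 13 | 8-(benzyloxy)-7-[5-(benzyloxy)-3-bromo-4-(tert-butyldimethylsilyloxy)-2-methylnaphthalen-1-yl]-1,3-dimethylisoquinoline | CC(C)(C)[Si](C)(C)Oc1c(Br)c(C)c(-c2ccc3cc(C)nc(C)c3c2OCc2ccccc2)c2cccc(OCc3ccccc3)c12
F10 | step 13 | 8-(benzyloxy)-4-[8-(benzyloxy)-1,3-dimethylisoquinolin-7-yl]-2-bromo-3-methylnaphthalen-1-ol | Oc1c(Br)c(C)c(-c2ccc3cc(C)nc(C)c3c2OCc2ccccc2)c2cccc(OCc3ccccc3)c12
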